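**Retrosynthetic overview**

1. C4–Br comes from the 4R alcohol by a retentive homoallylic substitution, and the alcohol from a CBS reduction of a C4 ketone. C8–Br, C9–Me and C9–Cl are built on a ring B cyclohexenone (α-bromination, axial methyl addition, deoxychlorination anti to Br).
2. The spiro carbon C6 becomes a stereocenter by enzymatic desymmetrization of an achiral spiro-cyclohexadienone; the C4 ketone comes from a nitro group (Nef).
3. Key disconnection: ring A is cut at C3–C4 and C1–C6. This is a formal [3+3] annulation of a phenol-nitroalkane with (Z)-3-bromobut-2-enyl methyl carbonate, in which the phenol is dearomatized and becomes ring B.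
4. Enabling feature: in the precursor the nitro-activated CH2 (future C4) and the para carbon of the 4-hydroxyphenyl ring (future C6) are two carbon nucleophiles held 1,3 by the gem-dimethyl carbon C5. The phenoxide lets the benzene ring give up aromaticity and become the C7–C11 dienone.
5. Ring order: ring B is present from the start as the benzene ring; ring A is closed in the key step.

Key step: step 5

Remark: all spiro compounds carry the locants of the target (C1 = methyl-bearing alkene carbon, C4 and C8 = CHBr, C5 = CMe2, C6 = spiro carbon, C9 = C(Me)Cl). Compounds 9 and 10 are racemic at the nitro-bearing carbon, a stereocenter that step 6 erases.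

**Route**

Step 1
Reactants: 1 4-methoxyphenylmagnesium bromide; 2 2-methyl-1-nitroprop-1-ene
Product: 3 1-methoxy-4-(2-methyl-1-nitropropan-2-yl)benzene
Conditions: THF, −78 to −20 °C; then AcOH, −78 °C
Reagents that add atoms: none
Why: Conjugate (Michael) addition of an aryl Grignard reagent to a nitroalkene should form the benzylic quaternary carbon (future C5) and, after C-protonation of the nitronate, the primary nitroalkane; no stereocenter is formed.

Step 2
Reactants: 3 1-methoxy-4-(2-methyl-1-nitropropan-2-yl)benzene
Product: 4 4-(2-methyl-1-nitropropan-2-yl)phenol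
Conditions: BBr3, CH2Cl2, −78 to 0 °C; then H2O
Reagents that add atoms: none
Why: Lewis-acid cleavage of the aryl methyl ether (BBr3 demethylation) should free the phenol that the key step needs, the nitro group being inert to it.

Step 3
Reactants: 5 but-2-yn-1-ol
Product: 7 (Z)-3-bromobut-2-en-1-ol, via sodium alkenylalanate 6 (not isolated)
Conditions: NaAlH2(OCH2CH2OMe)2, THF, 0 °C; then NBS, −78 °C
Reagents that add atoms: N-bromosuccinimide, BrN1C(=O)CCC1=O
Why: Hydroxyl-directed trans-hydroalumination of the propargylic alcohol places aluminium on C3 in a five-membered alanate, and bromodealumination with retention should give the (Z)-vinyl bromide (Br cis to CH2OH).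

Step 4
Reactants: 7 (Z)-3-bromobut-2-en-1-ol
Product: 8 (Z)-3-bromobut-2-en-1-yl methyl carbonate
Conditions: ClCO2Me, pyridine, CH2Cl2, 0 °C
Reagents that add atoms: methyl chloroformate, COC(=O)Cl
Why: O-acylation of the allylic alcohol gives a carbonate, a leaving group that ionizes only with palladium and then supplies its own methoxide base.

Step 5
Reactants: 4 4-(2-methyl-1-nitropropan-2-yl)phenol; 8 (Z)-3-bromobut-2-en-1-yl methyl carbonate
Product: 10 rac-1,5,5-trimethyl-4-nitrospiro[5.5]undeca-1,7,10-trien-9-one, via allylated nitrophenol 9 (not isolated)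
Conditions: Pd(dba)2 (5 mol %), 2-dicyclohexylphosphino-2′,4′,6′-triisopropylbiphenyl (XPhos, 10 mol %), Cs2CO3 (2.5 equiv), 1,4-dioxane, 25 °C then 90 °C
Reagents that add atoms: none
Why: Proposed new method: zerovalent palladium ionizes carbonate 8 to a π-allyl complex that the nitronate of 4 attacks at its unsubstituted terminus (C3–C4 bond, giving 9), and on warming the same catalyst inserts into the (Z)-vinyl bromide of 9, the phenoxide para carbon attacks the alkenylpalladium centre and C–C reductive elimination forms C1–C6 with loss of aromaticity. The closest known reaction types are the palladium-catalysed C-allylation of nitroalkanes (Tsuji–Trost) and the palladium-catalysed intramolecular arylative dearomatization of para-substituted phenols with tethered aryl bromides; the alkenyl bromide and the tandem are the new elements. Ring A closes as a six-membered ring by ipso (spiro) attack of the arene carbon on the alkenyl carbon, and the alkene stays endocyclic because the bromide is cis to the tether. The only new stereocenter is the nitro-bearing C4, which forms racemic and is erased in step 6, while C6 is not yet stereogenic because the two dienone arms are identical. The step needs C- over O-allylation, mono-allylation and C- over O-coupling of the phenoxide: phenyl allyl ethers re-ionize under π-allyl conditions and soft nitronates are C-allylated, the neopentyl environment blocks a second allylation, and only the para carbon can reach the alkenylpalladium centre through a six-membered ring.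

Step 6
Reactants: 10 rac-1,5,5-trimethyl-4-nitrospiro[5.5]undeca-1,7,10-trien-9-one
Product: 12 1,5,5-trimethylspiro[5.5]undeca-1,7,10-triene-4,9-dione, via sodium nitronate 11 (not isolated)
Conditions: NaOMe, MeOH, 0 °C; then TiCl3, NH4OAc, H2O, THF, 0 to 25 °C
Reagents that add atoms: water, O
Why: Reductive Nef reaction (McMurry variant): trivalent titanium reduces the nitronate to the imine, which hydrolyses to the C4 ketone under buffered conditions that should leave the dienone and the β,γ-alkene in place; the product is achiral.

Step 7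
Reactants: 12 1,5,5-trimethylspiro[5.5]undeca-1,7,10-triene-4,9-dione
Product: 13 (6S)-1,5,5-trimethylspiro[5.5]undeca-1,7-diene-4,9-dione
Conditions: ene-reductase of the Old Yellow Enzyme family (YqjM or OPR3, chosen by screening), NADP+ (cat.), glucose dehydrogenase, D-glucose, phosphate buffer pH 7, DMSO (5 %), 30 °C
Reagents that add atoms: none
Why: Biocatalytic desymmetrizing conjugate reduction of a 4,4-disubstituted cyclohexa-2,5-dienone: the enzyme reduces one of the two enantiotopic C=C bonds (C10=C11), which makes C6 a stereocenter under catalyst control (6S wanted).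

Step 8
Reactants: 13 (6S)-1,5,5-trimethylspiro[5.5]undeca-1,7-diene-4,9-dione
Product: 16 (6S,8S)-8-bromo-1,5,5-trimethylspiro[5.5]undec-1-ene-4,9-dione, via silyl enol ether 14 (not isolated), via C8-epimeric bromide 15 (not isolated)
Conditions: RhCl(PPh3)3 (1 mol %), Et3SiH, toluene, 50 °C; then NBS, THF, −78 °C; then LiBr, acetone, 25 °C
Reagents that add atoms: N-bromosuccinimide, BrN1C(=O)CCC1=O
Why: Regiospecific 1,4-hydrosilylation of the enone gives the C8=C9 enol ether, NBS brominates C8 only, and bromide exchange (SN2 epimerization of the α-bromoketone) should funnel both epimers to the equatorial 8S bromide, because an axial bromine would be syn-axial to C1, which sits axial on ring B while the bulkier C5 is equatorial.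

Step 9
Reactants: 16 (6S,8S)-8-bromo-1,5,5-trimethylspiro[5.5]undec-1-ene-4,9-dione
Product: 17 (6S,8S,9S)-8-bromo-9-hydroxy-1,5,5,9-tetramethylspiro[5.5]undec-1-en-4-one
Conditions: AlMe3 (4 equiv), toluene, −78 to −20 °C
Reagents that add atoms: trimethylaluminium, C[Al](C)C
Why: 1,2-Addition of excess AlMe3 to a cyclohexanone in a hydrocarbon solvent delivers methyl from the axial side (six-centre transition state with a second AlMe3), which should give the axial-methyl, equatorial-hydroxyl carbinol trans to the C8 bromine, while the neopentyl C4 ketone is too hindered to compete.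

Step 10
Reactants: 17 (6S,8S,9S)-8-bromo-9-hydroxy-1,5,5,9-tetramethylspiro[5.5]undec-1-en-4-one
Product: 18 (6S,8S,9S)-8-bromo-9-chloro-1,5,5,9-tetramethylspiro[5.5]undec-1-en-4-one
Conditions: 1-chloro-N,N,2-trimethylprop-1-en-1-amine, CH2Cl2, 0 to 25 °C
Reagents that add atoms: 1-chloro-N,N,2-trimethylprop-1-en-1-amine, CC(C)=C(Cl)N(C)C
Why: Neutral deoxychlorination of the tertiary alcohol (Ghosez reagent): ionization at C9 and return of chloride on the face anti to the C8 bromine, by ion-pair collapse with retention or by opening of the bridged bromonium ion at its tertiary carbon, should give the trans-diequatorial bromochloride.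

Step 11
Reactants: 18 (6S,8S,9S)-8-bromo-9-chloro-1,5,5,9-tetramethylspiro[5.5]undec-1-en-4-one
Product: 19 (4R,6S,8S,9S)-8-bromo-9-chloro-1,5,5,9-tetramethylspiro[5.5]undec-1-en-4-ol
Conditions: (S)-Me-CBS oxazaborolidine (20 mol %), catecholborane, toluene, −78 °C
Reagents that add atoms: none
Why: Corey–Bakshi–Shibata reduction: the catalyst tells the quaternary C5 (large) from the C3 methylene (small) and should set the 4R carbinol under reagent control, the alkyl halides and the trisubstituted alkene being inert to catecholborane at this temperature.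

Step 12
Reactants: 19 (4R,6S,8S,9S)-8-bromo-9-chloro-1,5,5,9-tetramethylspiro[5.5]undec-1-en-4-ol
Product: 21 (4R,6S,8S,9S)-4,8-dibromo-9-chloro-1,5,5,9-tetramethylspiro[5.5]undec-1-ene, via mesylate 20 (not isolated)
Conditions: MsCl, Et3N, CH2Cl2, 0 °C; then LiBr, butan-2-one, 60 °C
Reagents that add atoms: lithium bromide, [Li+].[Br-]
Why: Homoallylic substitution of the i-steroid (cyclopropylcarbinyl) type: the C1=C2 π bond displaces the mesylate from the back (C2–C4 bond, tertiary cation at C1) and bromide reopens the cyclopropane at C4 from the original face, so the neopentyl bromide should form with retention (4R) where a direct SN2 displacement is not feasible.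

**Compound list**

1 | 4-methoxyphenylmagnesium bromide | COc1ccc(cc1)[Mg]Br | starting material
2 | 2-methyl-1-nitroprop-1-ene | CC(C)=C[N+](=O)[O-] | starting material
3 | 1-methoxy-4-(2-methyl-1-nitropropan-2-yl)benzene | COc1ccc(cc1)C(C)(C)C[N+](=O)[O-] | intermediate
4 | 4-(2-methyl-1-nitropropan-2-yl)phenol | Oc1ccc(cc1)C(C)(C)C[N+](=O)[O-] | intermediate
5 | but-2-yn-1-ol | CC#CCO | starting material
6 | sodium 2,2-bis(2-methoxyethoxy)-3-methyl-2,5-dihydro-1,2-oxaaluminol-2-uide (cyclic alkenylalanate) | CC1=CCO[Al-]1(OCCOC)OCCOC.[Na+] | intermediate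
7 | (Z)-3-bromobut-2-en-1-ol | C/C(Br)=C/CO | intermediate
8 | (Z)-3-bromobut-2-en-1-yl methyl carbonate | C/C(Br)=C/COC(=O)OC | intermediate
9 | rac-4-[(5Z)-6-bromo-2-methyl-3-nitrohept-5-en-2-yl]phenol | Oc1ccc(cc1)C(C)(C)C(C/C=C(/C)Br)[N+](=O)[O-] | intermediate
10 | rac-1,5,5-trimethyl-4-nitrospiro[5.5]undeca-1,7,10-trien-9-one | CC1=CCC([N+](=O)[O-])C(C)(C)C12C=CC(=O)C=C2 | intermediate
11 | sodium nitronate of 10 | CC1=CCC(=[N+]([O-])[O-])C(C)(C)C12C=CC(=O)C=C2.[Na+] | intermediate
12 | 1,5,5-trimethylspiro[5.5]undeca-1,7,10-triene-4,9-dione | CC1=CCC(=O)C(C)(C)C12C=CC(=O)C=C2 | intermediate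
13 | (6S)-1,5,5-trimethylspiro[5.5]undeca-1,7-diene-4,9-dione | CC1=CCC(=O)C(C)(C)[C@]12CCC(=O)C=C2 | intermediate
14 | (6S)-1,5,5-trimethyl-9-[(triethylsilyl)oxy]spiro[5.5]undeca-1,8-dien-4-one | CC1=CCC(=O)C(C)(C)[C@]12CCC(O[Si](CC)(CC)CC)=CC2 | intermediate
15 | (6S,8R)-8-bromo-1,5,5-trimethylspiro[5.5]undec-1-ene-4,9-dione | CC1=CCC(=O)C(C)(C)[C@]12CCC(=O)[C@H](Br)C2 | intermediate
16 | (6S,8S)-8-bromo-1,5,5-trimethylspiro[5.5]undec-1-ene-4,9-dione | CC1=CCC(=O)C(C)(C)[C@]12CCC(=O)[C@@H](Br)C2 | intermediate
17 | (6S,8S,9S)-8-bromo-9-hydroxy-1,5,5,9-tetramethylspiro[5.5]undec-1-en-4-one | CC1=CCC(=O)C(C)(C)[C@]12CC[C@](C)(O)[C@@H](Br)C2 | intermediate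
18 | (6S,8S,9S)-8-bromo-9-chloro-1,5,5,9-tetramethylspiro[5.5]undec-1-en-4-one | CC1=CCC(=O)C(C)(C)[C@]12CC[C@](C)(Cl)[C@@H](Br)C2 | intermediate
19 | (4R,6S,8S,9S)-8-bromo-9-chloro-1,5,5,9-tetramethylspiro[5.5]undec-1-en-4-ol | CC1=CC[C@@H](O)C(C)(C)[C@]12CC[C@](C)(Cl)[C@@H](Br)C2 | intermediate
20 | (4R,6S,8S,9S)-8-bromo-9-chloro-1,5,5,9-tetramethylspiro[5.5]undec-1-en-4-yl methanesulfonate | CC1=CC[C@@H](OS(C)(=O)=O)C(C)(C)[C@]12CC[C@](C)(Cl)[C@@H](Br)C2 | intermediate
21 | (4R,6S,8S,9S)-4,8-dibromo-9-chloro-1,5,5,9-tetramethylspiro[5.5]undec-1-ene | CC1=CC[C@@H](Br)C(C)(C)[C@]12CC[C@](C)(Cl)[C@@H](Br)C2 | target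

**Step count and risks**

Total step count: 12. Longest linear sequence: 10 steps (1, 2, 5 to 12); steps 3 and 4 make the second fragment.

Steps most likely to fail:

1. Step 5 (proposed new method). What may go wrong: irreversible O-allylation or double allylation, erosion of the alkene geometry by syn–anti exchange in the π-allyl complex, and slow reductive elimination at the congested para carbon, so that the open phenol or oligomers are formed in place of the spirocycle. Fallback with known reactions, from 3 back to 10: double deprotonation of 3 (n-BuLi, 2 equiv, THF–HMPA, −90 °C) gives the α,α-dilithiated nitroalkane, which is C-alkylated by 1-bromobut-2-yne to rac-1-methoxy-4-(2-methyl-3-nitrohept-5-yn-2-yl)benzene F1. Electrophilic ipso-iodocyclization of this para-methoxyaryl alkyne (ICl, CH2Cl2, −78 °C, 6-endo-dig, O-methyl lost) closes C1–C6 and gives rac-2-iodo-1,5,5-trimethyl-4-nitrospiro[5.5]undeca-1,7,10-trien-9-one F2. Hydrodeiodination (Pd(PPh3)4, HCO2H, Et3N, DMF, 50 °C) gives 10, where the route is rejoined.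

2. Step 12. What may go wrong: migration of the anti-periplanar C5–C6 bond (ring contraction) or elimination may outrun π participation, bromide may stay on the tertiary cyclopropylcarbinyl position, and the tertiary chloride of ring B may exchange. Fallback, from 18 back to 21: reduction of 18 with the enantiomeric (R)-Me-CBS catalyst and catecholborane gives (4S,6S,8S,9S)-8-bromo-9-chloro-1,5,5,9-tetramethylspiro[5.5]undec-1-en-4-ol F3. Tf2O and pyridine (CH2Cl2, −40 °C) give its trifluoromethanesulfonate F4. Displacement with Bu4NBr (toluene, 0 to 25 °C) by direct SN2 inversion gives 21.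

3. Step 10. What may go wrong: E1 elimination of the tertiary carbinol, or delivery of chloride syn to bromine when the bromine fails to bridge.

Further compounds
F1 | step 5 | rac-1-methoxy-4-(2-methyl-3-nitrohept-5-yn-2-yl)benzene | COc1ccc(cc1)C(C)(C)C(CC#CC)[N+](=O)[O-]
F2 | step 5 | rac-2-iodo-1,5,5-trimethyl-4-nitrospiro[5.5]undeca-1,7,10-trien-9-one | CC1=C(I)CC([N+](=O)[O-])C(C)(C)C12C=CC(=O)C=C2
F3 | step 12 | (4S,6S,8S,9S)-8-bromo-9-chloro-1,5,5,9-tetramethylspiro[5.5]undec-1-en-4-ol | CC1=CC[C@H](O)C(C)(C)[C@]12CC[C@](C)(Cl)[C@@H](Br)C2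
F4 | step 12 | (4S,6S,8S,9S)-8-bromo-9-chloro-1,5,5,9-tetramethylspiro[5.5]undec-1-en-4-yl trifluoromethanesulfonate | CC1=CC[C@H](OS(=O)(=O)C(F)(F)F)C(C)(C)[C@]12CC[C@](C)(Cl)[C@@H](Br)C2
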